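## Structural features

The target is a longipinane sesquiterpenoid diester built on a fully substituted cyclobutane (C4, C5, C10, C11). The cyclobutane is bridged twice: across C4/C11 on one face by the enone unit C3(Me)=C2–C1(=O) (ring A, a 4-methylbicyclo[3.1.1]hept-3-en-2-one), and across C5/C10 on the other face by the chain C6–C7–C8–C9 (ring B, seven-membered). The four cyclobutane carbons are contiguous stereocentres, and C10 is quaternary with its methyl group on the ring-A face. C7 (angelate) and C9 (tiglate) are 1,3-anti carbinol centres, each next to a quaternary carbon (C6 gem-dimethyl, C10). The fragile parts are the (Z)-angelate, which isomerises to the tiglate under basic or nucleophilic conditions, the two hindered esters, which must be told apart before both are in place, and the cyclobutane, which opens if a radical or cation is generated on a carbon attached to it. The real difficulty lies in the relative and absolute configuration of the crowded cyclobutane, and in C7 and C9, which sit on a face that the distant enone barely differentiates. The plan exploits the β-methyl enone of ring A: cutting C2=C3 by a retro-aldol condensation leaves acetyl groups on C4 and C11 of a cyclobutane with a mirror plane through C5 and C10. One catalyst-controlled closure then makes C4 and C11 different and so defines all four cyclobutane stereocentres at once, C5 included.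

## Logic of the disconnections

**32 to 29 and 30.** The C7 O–acyl bond is cut first, because the angelate is the most labile group and should meet the fewest reagents. The gain is a hydroxy tiglate whose two oxygens are already differentiated. The forward step must acylate a neopentyl secondary alcohol without Z-to-E isomerisation.

**29 to 27 and 28.** The O9–acyl bond and the C7–H bond are cut together (Evans–Tishchenko retron). One reagent then puts the tiglate on O9 and sets C7 anti to C9, so no protecting group is needed to distinguish the two carbinols. The demand is intramolecular hydride delivery across ring B from a hemiacetal of an enal.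

**27 to 25 (via 26).** The C9–O bond is cut. The two faces of ring B differ only through remote ring A, so a ring-closing aldol addition would not control C9. The centre is therefore erased and re-installed under catalyst control. The gain is a dienone with no ring-B stereocentre. The forward step must distinguish the ring-B enone from the ring-A enone and must be ligand-controlled.

**25 to 24.** The C8=C9 bond is cut by a retro-aldol condensation, which opens ring B to a methyl ketone and a non-enolisable aldehyde. Only C8 can act as nucleophile, so the only demand is seven-membered ring closure.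

**24 to 19 (via 23, 22, 21, 20).** The C9 aldehyde goes back to a silyl-protected carbinol, and the C7–C8 bond is cut to a carboxylic acid plus a methyl-metal reagent. C8 is added only after ring A exists, so the meso precursor carries no third enolisable ketone. The forward ketone synthesis must tolerate an enone, which points to an organozinc acylation.

**19 to 18.** The C2=C3 bond is cut (key step). The bicyclic enone becomes an achiral meso diketone, and all absolute stereochemistry is moved into one catalytic step. The demand is closure to a strained bicyclo[3.1.1] system with discrimination between enantiotopic acetyl groups.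

**18 to 17.** Both acetyl C=O groups are traced to isopropenyl groups (ozonolysis retron). The ketones are unveiled only when nothing else in the molecule can react with them.

**17 to 14 (via 16, 15).** The C10 methyl is traced to the carboxamide that directed the C–H functionalisation. A secondary quinolinyl amide cis to two acetyl groups would close to hydroxy-lactams, and its quinoline ring would not survive ozone, so it must be gone before step 11. The deoxygenation must be a two-electron process that never puts a radical or cation on the carbon attached to the cyclobutane.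

**14 to 12 and 13.** The C4–C and C11–C bonds are cut as a double C–H alkenylation cis to the amide. The gain is a 1,3-disubstituted cyclobutane with no stereocentre. The demand is two successive palladacycle formations next to a quaternary carbon, with an alkenyl iodide as partner rather than the bromide.

**12 to 11.** The C5–H and C4–H bonds are cut (hydrogenation). This sets the only relative configuration that cannot be corrected later, C5 against C10, and avoids having to hydrolyse one of two diastereotopic esters selectively.

**11 to 5 (via 10, 9, 8, 6 and 7).** The geminal C10 substituents are traced to a symmetrical diester. In the flat cyclobutene the two esters are enantiotopic, so mono-hydrolysis raises no diastereomer question. C9 is lowered to the alcohol level here, because an ester cannot be reduced selectively once ketones are present. The tert-butyl ester at C7 is chosen so that hydroxide and LiBH4 leave it alone.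

**5 to 1 and 2 (via 4, 3).** The C5–C6 bond is cut (Reformatsky retron), followed by loss of water. The gain is two commercial compounds. C6 is quaternary, so the dehydration can only give the ring alkene.

## Other disconnections considered

**Alternative 1:** The pinane-type core is traced back, through a 1,2-shift, to a norbornene in which C10 is bonded to C1 instead of C11; that norbornene is then cut at C4–C5 and C1–C11. In the forward direction the tethered nitroalkene–silyloxycyclopentadiene A2 undergoes an intramolecular Diels–Alder reaction to the endo-nitro norbornene A1. Nitro reduction, desilylation and diazotisation then move C10 from C1 to C11 (Tiffeneau–Demjanov-type shift) and leave C1 as the ketone.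

- In favour: one step forms two C–C bonds, ring B and the bicyclic core. C7 and C9 arrive as differently silylated carbinols whose configuration was set in an open chain; on this point the alternative is better than the chosen plan, which needs a ligand-controlled borylation and a directed reduction late on. C10 carries its methyl from the start, which is also better than the amide-to-methyl detour. The polarity match (diene terminus C4 to nitroalkene carbon C5) and the anti-periplanar C1–C10 bond of the endo amine are as clear mechanistically as the aldol of the chosen plan.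
- Against: A2 needs a quaternary stereocentre on a cyclopentadiene and two carbinol centres, all set enantioselectively beforehand. Nitroalkenes can also react with silyl enol ethers as heterodienes to give cyclic nitronates. The ring switch turns a norbornane into a considerably more strained pinane skeleton, against the usual direction of such rearrangements, so migration of C2, hydride shifts and fragmentation are to be expected.
- Step economy: the linear assembly of A2 is expected to cost more steps than the eleven steps to the meso diketone. The chosen plan also draws its absolute configuration from an achiral intermediate.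

**Alternative 2:** The cut is C3–C4. In the forward direction a zerovalent palladium catalyst inserts into the (Z)-vinyl iodide of the cyclobutanone A4 and couples C3 with the C4 enolate, giving the bridged ketone A3.

- In favour: the ring closure is an irreversible C–C coupling, not limited by an aldol equilibrium; on this point the alternative is better than the chosen plan. The C10 methyl and its oxygenated partner are present from the start, again better. The later oxidation of the C1 methylene to the enone is an allylic oxidation of a well-behaved kind, and counts as equal.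
- Against: cyclobutanone enolates are strained and tend to self-condense or cleave under base, and reductive elimination must create the bicyclo[3.1.1] ring. A4 has two adjacent stereocentres, one quaternary, and needs its own asymmetric synthesis. After the key step, the C5 ketone must become C5–H bearing the tertiary C6 with defined configuration, by adding a hindered enolate to a bridging cyclobutanone and then deoxygenating with retention. That is harder than in the chosen plan, where C5 is set by hydrogenation before the ring system becomes crowded. Ring B is still to be built, with the same C7/C9 problem.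
- Step economy: more operations remain after the key step than in the chosen plan.

**Alternative 3:** The cut is C10–C11. In the forward direction the bis(trimethylsilyl enol ether) A6 of a cis-fused bicyclo[5.4.0]undecenedione is oxidised by one electron with (NH4)2Ce(NO3)6 or Cu(OTf)2, coupling C10 to C11 and giving the tricyclic dione A5.

- In favour: rings A and B are assembled first as an unstrained six/seven bicycle by ordinary annulation chemistry, and the cyclobutane is made last. Ring-B closure on a crowded cyclobutane is thus avoided, which is better than the chosen plan. C7 is already distinguished from C9 as a ketal, which is at least equal to the Tishchenko differentiation.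
- Against: oxidative enolate coupling to a four-membered ring that also creates a quaternary centre is rare. The radical cation must close a cyclobutane in competition with intermolecular coupling, α-oxygenation and dehydrogenation, and the cross-conjugated dienol ether offers more than one reactive carbon. The C9 and C7 ketones must then be reduced on a face that ring A hardly differentiates, so the stereochemical weakness of ring B is not removed. The absolute configuration at C4/C5 has to come from an earlier step.
- Step economy: the step count is comparable, but the key step is much less certain than a reversible, catalyst-controlled aldol.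

Key step: step 12

Assumption: 2-iodopropene (13) is taken as a purchased reagent, because the divalent/tetravalent palladium manifold of step 8 needs the alkenyl iodide, not the bromide.

Assumption: the hand of the catalysts in steps 12 and 18 is written as the working choice; the pseudo-enantiomeric amine and the antipodal ligand are commercial and invert the sense of induction if the first analysis requires it.

## Route

Step 1
Reactants: 1 diisopropyl 3-oxocyclobutane-1,1-dicarboxylate; 2 tert-butyl 2-bromo-2-methylpropanoate
Product: 4 diisopropyl 3-(1-tert-butoxy-2-methyl-1-oxopropan-2-yl)-3-hydroxycyclobutane-1,1-dicarboxylate, via Reformatsky zinc reagent 3 (not isolated)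
Conditions: Zn dust (TMSCl-activated), THF, 0 °C; then 1, 0 °C → rt; aq NH4Cl
Reagents that add atoms: none
Why: Reformatsky addition of a tertiary zinc ester enolate to a strained, unhindered cyclobutanone forms the C5–C6 bond; no stereocentre arises because C10 carries two identical esters.

Step 2
Reactants: 4 diisopropyl 3-(1-tert-butoxy-2-methyl-1-oxopropan-2-yl)-3-hydroxycyclobutane-1,1-dicarboxylate
Product: 5 diisopropyl 3-(1-tert-butoxy-2-methyl-1-oxopropan-2-yl)cyclobut-2-ene-1,1-dicarboxylate
Conditions: Ph2S[OC(CF3)2Ph]2 (Martin sulfurane), CH2Cl2, 0 °C → rt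
Reagents that add atoms: none
Why: Sulfurane dehydration of a tertiary alcohol; C6 has no hydrogen, so the only possible alkene is the ring alkene C4=C5. The neutral, cold conditions avoid cyclobutyl cation rearrangement and electrocyclic opening of the cyclobutene.

Step 3
Reactants: 5 diisopropyl 3-(1-tert-butoxy-2-methyl-1-oxopropan-2-yl)cyclobut-2-ene-1,1-dicarboxylate
Product: 6 rac-3-(1-tert-butoxy-2-methyl-1-oxopropan-2-yl)-1-(isopropoxycarbonyl)cyclobut-2-ene-1-carboxylic acid
Conditions: KOH (1.0 equiv), i-PrOH/H2O, 0 °C → rt; then aq HCl
Reagents that add atoms: potassium hydroxide, [K+].[OH-]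
Why: Malonate mono-saponification; the geminal esters are activated, the carboxylate formed protects the second one, and the tert-butyl ester is inert to hydroxide. The two isopropyl esters of the flat cyclobutene are enantiotopic, so the product is a single racemic compound.

Step 4
Reactants: 6 rac-3-(1-tert-butoxy-2-methyl-1-oxopropan-2-yl)-1-(isopropoxycarbonyl)cyclobut-2-ene-1-carboxylic acid; 7 quinolin-8-amine
Product: 9 isopropyl rac-3-(1-tert-butoxy-2-methyl-1-oxopropan-2-yl)-1-(quinolin-8-ylcarbamoyl)cyclobut-2-ene-1-carboxylate, via acid chloride 8 (not isolated)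
Conditions: 1-chloro-N,N,2-trimethylprop-1-en-1-amine, CH2Cl2, 0 °C → rt; then 7, pyridine, DMAP (cat.), rt
Reagents that add atoms: none
Why: Neutral acid chloride formation (no HCl, so the tert-butyl ester survives) followed by acylation of the weakly nucleophilic aromatic amine. The quaternary acid has no α-hydrogen, so no ketene pathway exists.

Step 5
Reactants: 9 isopropyl rac-3-(1-tert-butoxy-2-methyl-1-oxopropan-2-yl)-1-(quinolin-8-ylcarbamoyl)cyclobut-2-ene-1-carboxylate
Product: 10 tert-butyl rac-2-[3-(hydroxymethyl)-3-(quinolin-8-ylcarbamoyl)cyclobut-1-en-1-yl]-2-methylpropanoate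
Conditions: LiBH4, THF/MeOH, 0 °C → rt
Reagents that add atoms: none
Why: Chemoselective borohydride reduction of the isopropyl ester, activated by the geminal amide and lithium chelation. The secondary amide, the hindered tert-butyl ester and the alkene are not reduced, and C9 reaches the alcohol level before any ketone exists.

Step 6
Reactants: 10 tert-butyl rac-2-[3-(hydroxymethyl)-3-(quinolin-8-ylcarbamoyl)cyclobut-1-en-1-yl]-2-methylpropanoate
Product: 11 tert-butyl rac-2-methyl-2-[3-(quinolin-8-ylcarbamoyl)-3-(triisopropylsilyloxymethyl)cyclobut-1-en-1-yl]propanoate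
Conditions: TIPSOTf, 2,6-lutidine, CH2Cl2, −78 → 0 °C
Reagents that add atoms: triisopropylsilyl trifluoromethanesulfonate, CC(C)[Si](OS(=O)(=O)C(F)(F)F)(C(C)C)C(C)C
Why: Standard silylation of a primary alcohol. The bulky, non-coordinating silyl ether withstands the later palladium, zirconium, base and ozone steps and blocks the ring face that must not receive hydrogen.

Step 7
Reactants: 11 tert-butyl rac-2-methyl-2-[3-(quinolin-8-ylcarbamoyl)-3-(triisopropylsilyloxymethyl)cyclobut-1-en-1-yl]propanoate
Product: 12 tert-butyl 2-methyl-2-[3-(quinolin-8-ylcarbamoyl)-3-(triisopropylsilyloxymethyl)cyclobutyl]propanoate (amide trans to the C5 side chain; achiral)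
Conditions: H2 (1 atm), [Ir(cod)(PCy3)(py)]PF6 (5 mol %), CH2Cl2, rt
Reagents that add atoms: none
Why: Amide-directed homogeneous hydrogenation: the amide carbonyl binds iridium and hydrogen is delivered to the alkene face it occupies, while the silyloxymethyl group shields the other face. The new C5–H is therefore cis to the amide, which places the side chain trans to the amide and cis to C9 and sets the C5/C10 relationship.

Step 8
Reactants: 12 tert-butyl 2-methyl-2-[3-(quinolin-8-ylcarbamoyl)-3-(triisopropylsilyloxymethyl)cyclobutyl]propanoate; 13 2-iodopropene
Product: 14 tert-butyl 2-[2,4-di(prop-1-en-2-yl)-3-(quinolin-8-ylcarbamoyl)-3-(triisopropylsilyloxymethyl)cyclobutyl]-2-methylpropanoate (meso; both isopropenyl groups cis to the amide)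
Conditions: Pd(OAc)2 (15 mol %), Ag2CO3, (BnO)2P(O)OH (30 mol %), 13 (6 equiv), t-BuOMe, 90 °C, sealed tube
Reagents that add atoms: none
Why: 8-Aminoquinoline-directed β-C(sp3)–H alkenylation through five-membered palladacycles, with palladium shuttling between the divalent and tetravalent states and Ag2CO3 removing iodide. Both ring methylene C–H bonds cis to the amide react, on the face away from the C5 side chain, so C4 and C11 are set cis to each other and the product is meso.

Step 9
Reactants: 14 tert-butyl 2-[2,4-di(prop-1-en-2-yl)-3-(quinolin-8-ylcarbamoyl)-3-(triisopropylsilyloxymethyl)cyclobutyl]-2-methylpropanoate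
Product: 15 tert-butyl 2-[3-formyl-2,4-di(prop-1-en-2-yl)-3-(triisopropylsilyloxymethyl)cyclobutyl]-2-methylpropanoate (meso)
Conditions: Cp2Zr(H)Cl, THF, rt; then aq NaHCO3
Reagents that add atoms: none
Why: Schwartz-reagent reduction of the amide: after N–H deprotonation the C=O is hydrozirconated to a stable N,O-bound zirconium hemiaminal that gives the aldehyde on work-up. Esters and silyl ethers are inert, and 1,1-disubstituted alkenes react much more slowly than the amide.

Step 10
Reactants: 15 tert-butyl 2-[3-formyl-2,4-di(prop-1-en-2-yl)-3-(triisopropylsilyloxymethyl)cyclobutyl]-2-methylpropanoate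
Product: 17 tert-butyl 2-methyl-2-[3-methyl-2,4-di(prop-1-en-2-yl)-3-(triisopropylsilyloxymethyl)cyclobutyl]propanoate (meso), via hydrazone 16 (not isolated)
Conditions: N2H4·H2O, EtOH, 60 °C; then KOt-Bu, DMSO, rt
Reagents that add atoms: none
Why: Low-temperature Wolff–Kishner reduction, the classical conversion of a quaternary formyl group into an angular methyl. The anionic protonation and loss of N2 avoid a radical or cation next to the cyclobutane, and the tert-butyl ester and silyl ether tolerate the conditions.

Step 11
Reactants: 17 tert-butyl 2-methyl-2-[3-methyl-2,4-di(prop-1-en-2-yl)-3-(triisopropylsilyloxymethyl)cyclobutyl]propanoate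
Product: 18 tert-butyl 2-[2,4-diacetyl-3-methyl-3-(triisopropylsilyloxymethyl)cyclobutyl]-2-methylpropanoate (meso; acetyl groups on C4 and C11 cis to the C10 methyl and trans to the C5 side chain)
Conditions: O3, CH2Cl2/MeOH, −78 °C; then Me2S, −78 °C → rt; neutral work-up
Reagents that add atoms: ozone, [O-][O+]=O
Why: Ozonolysis of the two 1,1-disubstituted alkenes with reductive work-up, done after the ozone-sensitive quinoline has left. The all-trans-vicinal arrangement is also the thermodynamic one, so epimerisation at C4 or C11 does no harm, and the neutral work-up prevents premature achiral aldol closure.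

Step 12
Reactants: 18 tert-butyl 2-[2,4-diacetyl-3-methyl-3-(triisopropylsilyloxymethyl)cyclobutyl]-2-methylpropanoate
Product: 19 tert-butyl 2-[4,6-dimethyl-2-oxo-6-(triisopropylsilyloxymethyl)bicyclo[3.1.1]hept-3-en-7-yl]-2-methylpropanoate (ring A closed; C10 methyl syn to the enone bridge, C5 side chain and C9 silyloxymethyl anti to it; single enantiomer)
Conditions: 9-amino-9-deoxy-epi-quinine (20 mol %), AcOH (60 mol %), toluene, 4 Å MS, 0 → 40 °C
Reagents that add atoms: none
Why: Proposed new method: the primary amine condenses reversibly with either acetyl group to give the methyl-side enamine, its acetic acid salt hydrogen-bonds the carbonyl of the other acetyl, and the enamine carbon C2 adds to C3; the resulting ketol iminium loses water by E1cB to the conjugated C2=C3 iminium, whose hydrolysis releases 19 and the catalyst. The closest known reactions are the Hajos–Parrish-type amino-acid-catalysed aldol cyclisation and the primary-amine-salt-catalysed desymmetrising aldol condensation of 4-substituted heptane-2,6-diones to 5-substituted 3-methylcyclohex-2-enones; new here are the cyclobutane-locked 1,5-diketone and the strained bridged product. Ring A is closed in a 6-(enolendo)-exo-trig mode across the cis-1,3 positions of the cyclobutane, which is possible only because both acetyl groups stand on the same face. The extra strain of the bicyclo[3.1.1]heptene makes the addition reversible, so the elimination to the enone, helped by molecular sieves, has to pull the equilibrium. No relative configuration is created: C5 and C10 lie on the mirror plane of 18 and the cis relationship of C4 and C11 is already present, so the catalyst only chooses which enantiotopic acetyl is the donor (the one on C11, which keeps its carbonyl as C1) and which is the acceptor (the one on C4, whose carbonyl carbon becomes C3). That single choice fixes the absolute configuration of C4, C5, C10 and C11 together. The selectivities needed are enamine formation at the methyl group (the ring α-carbons are tertiary and would give a strained alkylidenecyclobutane), reaction with the second acetyl only (the tert-butyl ester has no α-hydrogen and is not electrophilic enough) and suppression of uncatalysed racemic closure, which the buffered non-polar medium at moderate temperature is chosen to secure. Should C4 or C11 epimerise through the enamine, only the isomer with both acetyl groups on the same face can cyclise, so any trans isomer is returned to the productive pool.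

Step 13
Reactants: 19 tert-butyl 2-[4,6-dimethyl-2-oxo-6-(triisopropylsilyloxymethyl)bicyclo[3.1.1]hept-3-en-7-yl]-2-methylpropanoate
Product: 20 2-[4,6-dimethyl-2-oxo-6-(triisopropylsilyloxymethyl)bicyclo[3.1.1]hept-3-en-7-yl]-2-methylpropanoic acid
Conditions: CF3CO2H, CH2Cl2, 0 °C
Reagents that add atoms: none
Why: Acidolysis of the tert-butyl ester through the tert-butyl cation, which does not depend on the hindrance of the acyl group. The enone and the primary triisopropylsilyl ether tolerate cold anhydrous acid.

Step 14
Reactants: 20 2-[4,6-dimethyl-2-oxo-6-(triisopropylsilyloxymethyl)bicyclo[3.1.1]hept-3-en-7-yl]-2-methylpropanoic acid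
Product: 22 4,6-dimethyl-7-(2-methyl-3-oxobutan-2-yl)-6-(triisopropylsilyloxymethyl)bicyclo[3.1.1]hept-3-en-2-one, via acid chloride 21 (not isolated)
Conditions: 1-chloro-N,N,2-trimethylprop-1-en-1-amine, CH2Cl2, rt; then MeZnCl, Pd(PPh3)4 (5 mol %), THF, 0 °C → rt
Reagents that add atoms: methylzinc chloride, C[Zn]Cl
Why: Negishi-type acylation of the acid chloride with a methylzinc reagent. Organozinc reagents add neither to the enone nor to the new ketone, so C8 is introduced chemoselectively and the C7 carboxyl becomes the methyl ketone.

Step 15
Reactants: 22 4,6-dimethyl-7-(2-methyl-3-oxobutan-2-yl)-6-(triisopropylsilyloxymethyl)bicyclo[3.1.1]hept-3-en-2-one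
Product: 23 6-(hydroxymethyl)-4,6-dimethyl-7-(2-methyl-3-oxobutan-2-yl)bicyclo[3.1.1]hept-3-en-2-one
Conditions: HF·pyridine, THF/pyridine, 0 °C → rt
Reagents that add atoms: none
Why: Fluoride cleavage of the silyl ether in a buffered, weakly acidic medium, which avoids base-induced aldol chemistry of the methyl ketone.

Step 16
Reactants: 23 6-(hydroxymethyl)-4,6-dimethyl-7-(2-methyl-3-oxobutan-2-yl)bicyclo[3.1.1]hept-3-en-2-one
Product: 24 2,6-dimethyl-7-(2-methyl-3-oxobutan-2-yl)-4-oxobicyclo[3.1.1]hept-2-ene-6-carbaldehyde
Conditions: Dess–Martin periodinane, NaHCO3, CH2Cl2, rt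
Reagents that add atoms: none
Why: Dess–Martin oxidation of a neopentyl primary alcohol to a non-enolisable aldehyde; the buffered conditions leave both ketones untouched.

Step 17
Reactants: 24 2,6-dimethyl-7-(2-methyl-3-oxobutan-2-yl)-4-oxobicyclo[3.1.1]hept-2-ene-6-carbaldehyde
Product: 25 longipina-2,8-diene-1,7-dione (tricyclic dienone; ring B closed with C8=C9)
Conditions: KOt-Bu (0.3 equiv), t-BuOH/THF, 0 → 40 °C
Reagents that add atoms: none
Why: Intramolecular aldol condensation (7-enolexo-exo-trig addition, then E1cB): C8 is the only enolisable position on the ring-B side and the C9 aldehyde cannot enolise, so the cycloheptenone is the only condensation product. The ring-A dienolate cannot reach C9 because its carbons lie on the opposite face of the cyclobutane, and the uncontrolled C9 centre of the aldol adduct is removed on purpose.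

Step 18
Reactants: 25 longipina-2,8-diene-1,7-dione
Product: 27 9-hydroxylongipin-2-ene-1,7-dione (C9–OH on the C11 side of ring B), via pinacol boronate 26 (not isolated)
Conditions: CuCl (5 mol %), NaOt-Bu (10 mol %), (R)-1-[(SP)-2-(diphenylphosphino)ferrocenyl]ethyldicyclohexylphosphine (6 mol %), B2pin2, MeOH, THF, rt; then NaBO3·4H2O, THF/H2O, rt
Reagents that add atoms: sodium perborate, [Na+].[Na+].O[B-]1(O)OO[B-](O)(O)OO1
Why: Copper-catalysed enantioselective conjugate borylation of the β-monosubstituted ring-B enone, followed by stereoretentive oxidation of the C–B bond. The two faces of C8=C9 differ only through distant ring A, so the chiral ligand decides the C9 configuration, and the β,β-disubstituted ring-A enone is far less reactive toward the borylcopper species.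

Step 19
Reactants: 27 9-hydroxylongipin-2-ene-1,7-dione; 28 (E)-2-methylbut-2-enal (tiglaldehyde)
Product: 29 7-hydroxy-1-oxolongipin-2-en-9-yl (E)-2-methylbut-2-enoate (C7–OH anti to the C9 tiglate)
Conditions: SmI2 (25 mol %), 28 (6 equiv), THF, −10 °C
Reagents that add atoms: none
Why: Evans–Tishchenko reduction: the samarium-bound hemiacetal from the C9 hydroxyl and the aldehyde delivers its hydride to the C7 ketone through a six-membered transition state, which sets C7 1,3-anti to C9 and leaves the oxidised aldehyde on O9 as the tiglate. The C1 ketone has no β-hydroxyl and is not reduced.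

Step 20
Reactants: 29 7-hydroxy-1-oxolongipin-2-en-9-yl (E)-2-methylbut-2-enoate; 30 (Z)-2-methylbut-2-enoic acid (angelic acid)
Product: 32 7-[(Z)-2-methylbut-2-enoyloxy]-9-[(E)-2-methylbut-2-enoyloxy]longipin-2-en-1-one (target CNP0236543.4), via mixed anhydride 31 (not isolated)
Conditions: 30, 2,4,6-trichlorobenzoyl chloride, Et3N, toluene, rt; then 29, toluene, 80 °C
Reagents that add atoms: none
Why: Yamaguchi-type esterification of the hindered C7 alcohol with the preformed angelic 2,4,6-trichlorobenzoic anhydride in hot toluene without a nucleophilic pyridine catalyst, conditions under which the angeloyl group is transferred without Z-to-E isomerisation. It is placed last because the angelate is the most labile group.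

## Compound list

1 | diisopropyl 3-oxocyclobutane-1,1-dicarboxylate | CC(C)OC(=O)C1(CC(=O)C1)C(=O)OC(C)C | starting material
2 | tert-butyl 2-bromo-2-methylpropanoate | CC(C)(C)OC(=O)C(C)(C)Br | starting material
3 | tert-butyl 2-(bromozincio)-2-methylpropanoate (Reformatsky reagent) | CC(C)(C)OC(=O)C(C)(C)[Zn]Br | intermediate (not isolated)
4 | diisopropyl 3-(1-tert-butoxy-2-methyl-1-oxopropan-2-yl)-3-hydroxycyclobutane-1,1-dicarboxylate | CC(C)OC(=O)C1(CC(O)(C1)C(C)(C)C(=O)OC(C)(C)C)C(=O)OC(C)C | intermediate
5 | diisopropyl 3-(1-tert-butoxy-2-methyl-1-oxopropan-2-yl)cyclobut-2-ene-1,1-dicarboxylate | CC(C)OC(=O)C1(CC(=C1)C(C)(C)C(=O)OC(C)(C)C)C(=O)OC(C)C | intermediate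
6 | rac-3-(1-tert-butoxy-2-methyl-1-oxopropan-2-yl)-1-(isopropoxycarbonyl)cyclobut-2-ene-1-carboxylic acid | CC(C)OC(=O)C1(CC(=C1)C(C)(C)C(=O)OC(C)(C)C)C(O)=O | intermediate
7 | quinolin-8-amine | Nc1cccc2cccnc12 | starting material
8 | isopropyl rac-1-(chlorocarbonyl)-3-(1-tert-butoxy-2-methyl-1-oxopropan-2-yl)cyclobut-2-ene-1-carboxylate | CC(C)OC(=O)C1(CC(=C1)C(C)(C)C(=O)OC(C)(C)C)C(Cl)=O | intermediate (not isolated)
9 | isopropyl rac-3-(1-tert-butoxy-2-methyl-1-oxopropan-2-yl)-1-(quinolin-8-ylcarbamoyl)cyclobut-2-ene-1-carboxylate | CC(C)OC(=O)C1(CC(=C1)C(C)(C)C(=O)OC(C)(C)C)C(=O)Nc1cccc2cccnc12 | intermediate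
10 | tert-butyl rac-2-[3-(hydroxymethyl)-3-(quinolin-8-ylcarbamoyl)cyclobut-1-en-1-yl]-2-methylpropanoate | OCC1(CC(=C1)C(C)(C)C(=O)OC(C)(C)C)C(=O)Nc1cccc2cccnc12 | intermediate
11 | tert-butyl rac-2-methyl-2-[3-(quinolin-8-ylcarbamoyl)-3-(triisopropylsilyloxymethyl)cyclobut-1-en-1-yl]propanoate | CC(C)[Si](OCC1(CC(=C1)C(C)(C)C(=O)OC(C)(C)C)C(=O)Nc1cccc2cccnc12)(C(C)C)C(C)C | intermediate
12 | tert-butyl 2-methyl-2-[3-(quinolin-8-ylcarbamoyl)-3-(triisopropylsilyloxymethyl)cyclobutyl]propanoate, amide trans to the side chain | CC(C)(C)OC(=O)C(C)(C)[C@H]1C[C@](CO[Si](C(C)C)(C(C)C)C(C)C)(C(=O)Nc2cccc3cccnc23)C1 | intermediate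
13 | 2-iodopropene | CC(I)=C | starting material
14 | tert-butyl 2-[2,4-di(prop-1-en-2-yl)-3-(quinolin-8-ylcarbamoyl)-3-(triisopropylsilyloxymethyl)cyclobutyl]-2-methylpropanoate, meso, isopropenyl groups cis to the amide | CC(=C)[C@H]1[C@H](C(C)(C)C(=O)OC(C)(C)C)[C@@H](C(C)=C)[C@]1(C(=O)Nc2cccc3cccnc23)CO[Si](C(C)C)(C(C)C)C(C)C | intermediate
15 | tert-butyl 2-[3-formyl-2,4-di(prop-1-en-2-yl)-3-(triisopropylsilyloxymethyl)cyclobutyl]-2-methylpropanoate, meso | CC(=C)[C@H]1[C@H](C(C)(C)C(=O)OC(C)(C)C)[C@@H](C(C)=C)[C@]1(C=O)CO[Si](C(C)C)(C(C)C)C(C)C | intermediate
16 | hydrazone of 15 | CC(=C)[C@H]1[C@H](C(C)(C)C(=O)OC(C)(C)C)[C@@H](C(C)=C)[C@]1(C=NN)CO[Si](C(C)C)(C(C)C)C(C)C | intermediate (not isolated)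
17 | tert-butyl 2-methyl-2-[3-methyl-2,4-di(prop-1-en-2-yl)-3-(triisopropylsilyloxymethyl)cyclobutyl]propanoate, meso | CC(=C)[C@H]1[C@H](C(C)(C)C(=O)OC(C)(C)C)[C@@H](C(C)=C)[C@]1(C)CO[Si](C(C)C)(C(C)C)C(C)C | intermediate
18 | tert-butyl 2-[2,4-diacetyl-3-methyl-3-(triisopropylsilyloxymethyl)cyclobutyl]-2-methylpropanoate, meso (precursor of the key step) | CC(=O)[C@H]1[C@H](C(C)(C)C(=O)OC(C)(C)C)[C@@H](C(C)=O)[C@]1(C)CO[Si](C(C)C)(C(C)C)C(C)C | intermediate
19 | tert-butyl 2-[4,6-dimethyl-2-oxo-6-(triisopropylsilyloxymethyl)bicyclo[3.1.1]hept-3-en-7-yl]-2-methylpropanoate (product of the key step) | CC(C)(C)OC(=O)C(C)(C)[C@H]1[C@@H]2C(C)=CC(=O)[C@H]1[C@]2(C)CO[Si](C(C)C)(C(C)C)C(C)C | intermediate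
20 | 2-[4,6-dimethyl-2-oxo-6-(triisopropylsilyloxymethyl)bicyclo[3.1.1]hept-3-en-7-yl]-2-methylpropanoic acid | OC(=O)C(C)(C)[C@H]1[C@@H]2C(C)=CC(=O)[C@H]1[C@]2(C)CO[Si](C(C)C)(C(C)C)C(C)C | intermediate
21 | acid chloride of 20 | ClC(=O)C(C)(C)[C@H]1[C@@H]2C(C)=CC(=O)[C@H]1[C@]2(C)CO[Si](C(C)C)(C(C)C)C(C)C | intermediate (not isolated)
22 | 4,6-dimethyl-7-(2-methyl-3-oxobutan-2-yl)-6-(triisopropylsilyloxymethyl)bicyclo[3.1.1]hept-3-en-2-one | CC(=O)C(C)(C)[C@H]1[C@@H]2C(C)=CC(=O)[C@H]1[C@]2(C)CO[Si](C(C)C)(C(C)C)C(C)C | intermediate
23 | 6-(hydroxymethyl)-4,6-dimethyl-7-(2-methyl-3-oxobutan-2-yl)bicyclo[3.1.1]hept-3-en-2-one | CC(=O)C(C)(C)[C@H]1[C@@H]2C(C)=CC(=O)[C@H]1[C@]2(C)CO | intermediate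
24 | 2,6-dimethyl-7-(2-methyl-3-oxobutan-2-yl)-4-oxobicyclo[3.1.1]hept-2-ene-6-carbaldehyde | CC(=O)C(C)(C)[C@H]1[C@@H]2C(C)=CC(=O)[C@H]1[C@]2(C)C=O | intermediate
25 | longipina-2,8-diene-1,7-dione | O=C1C=C[C@@]2(C)[C@@H]3C(=O)C=C(C)[C@H]2[C@@H]3C1(C)C | intermediate
26 | 9-(4,4,5,5-tetramethyl-1,3,2-dioxaborolan-2-yl)longipin-2-ene-1,7-dione | O=C1C[C@@H](B4OC(C)(C)C(C)(C)O4)[C@@]2(C)[C@@H]3C(=O)C=C(C)[C@H]2[C@@H]3C1(C)C | intermediate (not isolated)
27 | 9-hydroxylongipin-2-ene-1,7-dione | O=C1C[C@@H](O)[C@@]2(C)[C@@H]3C(=O)C=C(C)[C@H]2[C@@H]3C1(C)C | intermediate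
28 | (E)-2-methylbut-2-enal (tiglaldehyde) | C/C=C(\C)C=O | starting material
29 | 7-hydroxy-1-oxolongipin-2-en-9-yl (E)-2-methylbut-2-enoate | O[C@@H]1C[C@@H](OC(=O)/C(C)=C/C)[C@@]2(C)[C@@H]3C(=O)C=C(C)[C@H]2[C@@H]3C1(C)C | intermediate
30 | (Z)-2-methylbut-2-enoic acid (angelic acid) | C/C=C(/C)C(O)=O | starting material
31 | (Z)-2-methylbut-2-enoic 2,4,6-trichlorobenzoic anhydride | C/C=C(/C)C(=O)OC(=O)c1c(Cl)cc(Cl)cc1Cl | intermediate (not isolated)
32 | 7-[(Z)-2-methylbut-2-enoyloxy]-9-[(E)-2-methylbut-2-enoyloxy]longipin-2-en-1-one (CNP0236543.4) | C/C=C(/C)C(=O)O[C@@H]1C[C@@H](OC(=O)/C(C)=C/C)[C@@]2(C)[C@@H]3C(=O)C=C(C)[C@H]2[C@@H]3C1(C)C | target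

## Step count and least certain steps

Total: 20 steps. Longest linear sequence: 20 steps (1 to 32); 2, 7, 13, 28 and 30 enter as purchased reagents.

**Step 12 (key step, proposed new method).** Three things can go wrong. The closure may stall at the diketone or the ketol, because forming the bicyclo[3.1.1]heptene adds ring strain and the aldol addition is reversible. The catalyst may discriminate the enantiotopic acetyl groups poorly or in the opposite sense. An achiral acid- or base-promoted closure may compete. The fallback uses known reactions and replaces the reversible, catalytic aldol by an irreversible alkylation after a reductive desymmetrisation. It sets out from 18: enantiotopos-selective mono-reduction with a ketoreductase, or with the Me-CBS oxazaborolidine and catecholborane, gives the hydroxy ketone F1, in which the acetyl on C4 has become a 1-hydroxyethyl group. Mesylation gives the mesylate F2. Kinetic deprotonation of the remaining acetyl at its methyl group (LiHMDS, THF, −78 °C → rt) and intramolecular alkylation with inversion close ring A as the saturated 4-methylbicyclo[3.1.1]heptan-2-one F3. Dehydrogenation with IBX (DMSO/toluene, 70 °C) introduces C2=C3 and returns to the route at 19.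

**Step 8.** The reaction may stop after the first alkenylation, because the second palladacycle must form between a quaternary carbon and an α-branched alkenyl group; the amide nitrogen may also add to the first isopropenyl group. The fallback installs slimmer two-carbon units and builds the isopropenyl groups afterwards. It sets out from 12: double C–H alkynylation with (bromoethynyl)triisopropylsilane (Pd(OAc)2, AgOAc, toluene, 110 °C) gives the bis(silylalkynyl) amide F4. AgF in MeCN removes the two alkynyl silyl groups to give the diyne F5. Zirconium-catalysed methylalumination (Me3Al, Cp2ZrCl2, CH2Cl2) and protonolysis turn each terminal alkyne into an isopropenyl group and return to the route at 14.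

**Step 9.** Hydrozirconation of the very hindered amide may be slow, so that hydrozirconation of the isopropenyl groups competes. The fallback activates the amide instead. It sets out from 14: Boc2O and DMAP (MeCN, 60 °C) give the N-Boc imide F6, LiBH4 (THF/MeOH) cleaves the activated acyl–nitrogen bond to the neopentyl alcohol F7, and Dess–Martin oxidation returns to the route at 15.

**Step 10.** Hydrazone formation at the flanked aldehyde may be incomplete. The strongly basic medium may also open the cyclobutane through carbanion character at the exocyclic carbon, or move the isopropenyl double bonds. The fallback replaces the diazene anion by a hydride displacement. It sets out from 15: NaBH4 (MeOH, 0 °C) gives the alcohol F7 (the compound already met under step 9), MsCl and Et3N give the mesylate F8, and NaBH4 in DMSO at 90 °C displaces the mesylate and returns to the route at 17.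

**Step 18.** Conjugate borylation at the neopentyl β-carbon may be sluggish, facial discrimination by the ligand may be incomplete, and the ring-A enone may begin to react under forcing conditions. The fallback introduces the C9 oxygen by epoxidation. It sets out from 25: amine-salt-catalysed nucleophilic epoxidation (9-amino-9-deoxy-epi-quinine bis(trifluoroacetate), aqueous H2O2, dioxane, 35 °C) gives the cis-α,β-epoxy ketone F9. Reductive opening at C8 with the phenylselenide reagent made from (PhSe)2 and NaBH4 (EtOH, AcOH, 0 °C) returns to the route at 27.

**Step 19.** The conjugated aldehyde may form the hemiacetal reluctantly and transfer hydride slowly, so that retro-aldol opening of 27 or acyl migration competes. The fallback separates acylation from reduction. It sets out from 27: tiglic anhydride with Sc(OTf)3 (MeCN, −20 °C) gives the β-tigloyloxy ketone F10 under non-basic conditions that avoid elimination. CBS reduction (Me-CBS oxazaborolidine, catecholborane, −78 °C), with the quaternary C6 acting as the large group, then reduces the C7 ketone from the face that leaves O7 anti to O9 and returns to the route at 29.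

## Further compounds

F1 | step 12 | tert-butyl 2-[2-acetyl-4-[(S)-1-hydroxyethyl]-3-methyl-3-(triisopropylsilyloxymethyl)cyclobutyl]-2-methylpropanoate (hydroxyethyl on C4) | C[C@H](O)[C@H]1[C@H](C(C)(C)C(=O)OC(C)(C)C)[C@@H](C(C)=O)[C@]1(C)CO[Si](C(C)C)(C(C)C)C(C)C
F2 | step 12 | methanesulfonate of F1 | C[C@H](OS(C)(=O)=O)[C@H]1[C@H](C(C)(C)C(=O)OC(C)(C)C)[C@@H](C(C)=O)[C@]1(C)CO[Si](C(C)C)(C(C)C)C(C)C
F3 | step 12 | tert-butyl 2-[4,6-dimethyl-2-oxo-6-(triisopropylsilyloxymethyl)bicyclo[3.1.1]heptan-7-yl]-2-methylpropanoate | CC(C)(C)OC(=O)C(C)(C)[C@H]1[C@@H]2[C@@H](C)CC(=O)[C@H]1[C@]2(C)CO[Si](C(C)C)(C(C)C)C(C)C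
F4 | step 8 | tert-butyl 2-methyl-2-[3-(quinolin-8-ylcarbamoyl)-3-(triisopropylsilyloxymethyl)-2,4-bis(triisopropylsilylethynyl)cyclobutyl]propanoate, meso | CC(C)[Si](C#C[C@H]1[C@H](C(C)(C)C(=O)OC(C)(C)C)[C@@H](C#C[Si](C(C)C)(C(C)C)C(C)C)[C@]1(C(=O)Nc2cccc3cccnc23)CO[Si](C(C)C)(C(C)C)C(C)C)(C(C)C)C(C)C
F5 | step 8 | tert-butyl 2-[2,4-diethynyl-3-(quinolin-8-ylcarbamoyl)-3-(triisopropylsilyloxymethyl)cyclobutyl]-2-methylpropanoate, meso | C#C[C@H]1[C@H](C(C)(C)C(=O)OC(C)(C)C)[C@@H](C#C)[C@]1(C(=O)Nc2cccc3cccnc23)CO[Si](C(C)C)(C(C)C)C(C)C
F6 | step 9 | N-tert-butoxycarbonyl derivative of 14 | CC(=C)[C@H]1[C@H](C(C)(C)C(=O)OC(C)(C)C)[C@@H](C(C)=C)[C@]1(C(=O)N(C(=O)OC(C)(C)C)c2cccc3cccnc23)CO[Si](C(C)C)(C(C)C)C(C)C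
F7 | step 9 | tert-butyl 2-[3-(hydroxymethyl)-2,4-di(prop-1-en-2-yl)-3-(triisopropylsilyloxymethyl)cyclobutyl]-2-methylpropanoate, meso | CC(=C)[C@H]1[C@H](C(C)(C)C(=O)OC(C)(C)C)[C@@H](C(C)=C)[C@]1(CO)CO[Si](C(C)C)(C(C)C)C(C)C
F8 | step 10 | methanesulfonate of F7 | CC(=C)[C@H]1[C@H](C(C)(C)C(=O)OC(C)(C)C)[C@@H](C(C)=C)[C@]1(COS(C)(=O)=O)CO[Si](C(C)C)(C(C)C)C(C)C
F9 | step 18 | 8,9-epoxylongipin-2-ene-1,7-dione (epoxide oxygen on the C11 side) | O=C1[C@H]4O[C@H]4[C@@]2(C)[C@@H]3C(=O)C=C(C)[C@H]2[C@@H]3C1(C)C
F10 | step 19 | 1,7-dioxolongipin-2-en-9-yl (E)-2-methylbut-2-enoate | O=C1C[C@@H](OC(=O)/C(C)=C/C)[C@@]2(C)[C@@H]3C(=O)C=C(C)[C@H]2[C@@H]3C1(C)C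
A1 | alternative 1 | endo-nitro norbornene with bridgehead trimethylsilyloxy C1, bridge C10 and ring B closed | C[Si](C)(C)O[C@]12C=C(C)[C@H]([C@@]1(C)[C@H](O[Si](CC)(CC)CC)C[C@@H](O[Si](C)(C)C(C)(C)C)C3(C)C)[C@H]3[C@H]2[N+](=O)[O-]
A2 | alternative 1 | 5-methyl-5-(nitroalkenyl chain)-1-trimethylsilyloxy-3-methylcyclopentadiene, the Diels–Alder precursor | C[Si](C)(C)OC1=CC(C)=C[C@@]1(C)[C@H](O[Si](CC)(CC)CC)C[C@@H](O[Si](C)(C)C(C)(C)C)C(C)(C)/C=C/[N+](=O)[O-]
A3 | alternative 2 | 2,7-dimethyl-7-(triisopropylsilyloxymethyl)bicyclo[3.1.1]hept-2-en-6-one | O=C1[C@@H]2C(C)=CC[C@H]1[C@]2(C)CO[Si](C(C)C)(C(C)C)C(C)C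
A4 | alternative 2 | 2-[(Z)-3-iodobut-2-enyl]-3-methyl-3-(triisopropylsilyloxymethyl)cyclobutanone | O=C1C[C@@](C)(CO[Si](C(C)C)(C(C)C)C(C)C)[C@@H]1C/C=C(/C)I
A5 | alternative 3 | longipin-2-ene-1,9-dione 7-ethylene ketal | O=C1CC2(OCCO2)C(C)(C)[C@H]3[C@@H]4C(C)=CC(=O)[C@H]3[C@]14C
A6 | alternative 3 | bis(trimethylsilyl enol ether) of the cis-fused bicyclo[5.4.0]undecenedione ketal | C[Si](C)(C)OC1=C(C)[C@H]2C(C)=CC(O[Si](C)(C)C)=C[C@H]2C(C)(C)C3(OCCO3)C1
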